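Each product formed uses up one starting material, so in every flask the share of the charge turned and the share left add up to one, and I reckon in those shares.

| setting | Monday's | Sunday's | Tuesday's | Wednesday's | Thursday's |
|---|---|---|---|---|---|
| starting material | 80.0 mM | 80.0 mM | 40.0 mM | 80.0 mM | 32.0 mM |
| partner | 160 mM | 160 mM | 160 mM | 240 mM | 64.0 mM |
| product |  | 24.0 mM |  |  |  |
| time |  |  |  |  | 51 min |

| Monday's run: time / min | Monday's run: [product] / mM | Sunday's run: time / min | Sunday's run: [product] / mM | Tuesday's run: time / min | Tuesday's run: [product] / mM | Wednesday's run: time / min | Wednesday's run: [product] / mM |
|---|---|---|---|---|---|---|---|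
| 2.0 | 0.7 | 2.0 | 27.7 | 2.0 | 0.3 | 2.0 | 1.0 |
| 3.5 | 1.4 | 3.5 | 30.4 | 3.5 | 0.8 | 3.5 | 2.4 |
| 6.0 | 3.0 | 6.0 | 34.6 | 6.0 | 1.4 | 6.0 | 3.5 |
| 10 | 4.8 | 10 | 42.4 | 10 | 2.7 | 10 | 6.4 |
| 17 | 10.9 | 17 | 56.3 | 17 | 3.8 | 17 | 13.8 |
| 30 | 22.3 | 30 | 75.5 | 30 | 7.8 | 30 | 32.6 |
| 51 | 46.0 | 51 | 93.5 | 51 | 15.0 | 51 | 59.3 |

(scatter of a reading: 0.4 mM)

- Overall: starting material + partner -> product.
- Constant volume, constant temperature.
- Readings of a species count what is bound in complexes too.
- "The second partner" is partner.
- An order is taken over about fifteen percent of the charge, up and down.

- how the opening rate goes with [starting material] round the charge of the Monday's run: the exponent of the rate at two percent of starting material gone to product (one fixed amount of product, the same in the runs compared)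
- how the opening rate goes with [partner] round the charge of the Monday's run: the exponent of the rate at two percent of starting material gone to product
- product in the Thursday's run at 51 min, as a share of the starting material charged

Where does Monday's run head? Starting material is the limiting reagent, 80.0 mM against 160 mM of partner, so its share turned heads for one, and at 51 min it reads 57.5%.

How fast does it get there? Monday's run makes 0.480 mM min⁻¹ over its first 10 min, while Sunday's run, with the same charge and 24.0 mM of product added, makes 1.77 mM min⁻¹ over its first 6.0 min. These readings give a speed-up of 3.68, which is autocatalysis.

What do you carry from that? Suppose the rate climbs in a straight line with product. The seed then adds 2.68 unassisted rates, so one unassisted rate corresponds to 8.95 mM. This is the crossover amount, the product at which the product-assisted route matches the unassisted one.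

Isn't that a share of the charge? No, it is an amount, and that is the weak spot in copying Monday's curve. It is 11.2% of Monday's charge but 28.0% of Thursday's, a larger share, so Thursday's run starts with less help from its own product.

So what is your number? Take the clock L, the logarithm of (crossover share plus share turned) over (crossover share times share left). If the rate goes as the starting material left times crossover amount plus product, then with partner treated as fixed the clock grows steadily, at a pace proportional to crossover amount plus charge. Monday's run reaches 2.67 at 51 min. At 30 min, Wednesday's clock over Monday's gives a partner exponent of 0.657, as a reading. Scaling for Thursday's charges gives a clock of 0.673, which is 17.4% turned at 51 min.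

The forecast, made separately, gives an order of 1 in starting material, an order of 0.75 in partner, and 14.5% for Thursday's run, within 11% to 19%; that Thursday figure stands below mine. Its ground for the partner order: “which suggests partial saturation in partner”.

The flask gives an order of 1.0 in starting material, an order of 0.57 in partner, and 19.0% for Thursday's run.

    starting material + partner → product + by-product (0.1548 M⁻¹ min⁻¹)
    starting material + partner + product → 2 product (19.68 M⁻² min⁻¹)
    2 partner ⇌ idle reagent dimer, settled at all times (54.10 M⁻¹)

At the same amount made, Wednesday's run goes 1.3 times as fast as Monday's. Thursday's 19.0% is 6.08 mM of product, less than the crossover amount of 8.95 mM. The clock, taken from Monday's half-time of 45.2 min, puts Tuesday's half-time at 64.1 min, and Tuesday's run gives 63.0 min.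

The runs come from a simulation with constants of no real substance, noise included.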